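The synthesis rests on one disconnection: the ten-membered ring is grown out of the six-membered ring of (R)-carvone. In briarane numbering C4–C9 (with C16 and C17–C19) is the carvone p-menthane unit, and C2=C3–C4–C9–C10=C1 is a 3-oxy-1,5-diene whose far alkene lies in ring A. A single anionic oxy-Cope shift of alkoxide 15 breaks C4–C9 and joins C1 to C2, giving at once the ring A-fused cyclodecadienone, the quaternary C1, the C2 silane (masked hydroxyl) and the C4 ketone. The precursor 14 is a carvone-derived cyclohexenol with an (E)-2-silylvinyl group on C4 and the ring A cyclohexenyl group on C9, trans to the isopropenyl group.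

Key step: step 9

Remarks on the chemistry:
- Briarane numbering is used for every intermediate, also before the rings exist (carvone C1–C6 become C4, C5, C6, C7, C8, C9; its methyl is C16, its isopropenyl group C17–C19).
- C10 in 6 and 7 is a mixture that step 4 removes; 24–30 are carried as C17 epimers until step 21.
- In 17 the chain C2–C8 lies across the face of the (Z)-C9=C10 alkene anti to C15. An external reagent (a borane included) would therefore add to C10 syn to C15 and give the cis ring fusion. C10 is set instead by an epoxide-to-ketone hydride shift and C9 by ketone reduction (steps 10, 11, 13).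

Step 1
Reactants: 1 4-methoxy-2-methylphenol
Product: 2 4,4-dimethoxy-2-methylcyclohexa-2,5-dien-1-one
Conditions: PhI(OAc)2, MeOH, 0 °C
Reagents that add atoms: methanol, CO
Why: Oxidative dearomatisation of a 4-alkoxyphenol with PhI(OAc)2 in methanol, in which the solvent traps the ring at C4 to give the quinone monoketal.

Step 2
Reactants: 2 4,4-dimethoxy-2-methylcyclohexa-2,5-dien-1-one
Product: 3 4,4-dimethoxy-2-methylcyclohex-2-en-1-one
Conditions: H2 (1 atm), RhCl(PPh3)3 (5 mol %), benzene, rt
Reagents that add atoms: none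
Why: Homogeneous hydrogenation with RhCl(PPh3)3 is governed by alkene substitution, so the disubstituted C5=C6 bond should be saturated and the methyl-bearing enone kept, as in the 1,2-selective reduction of steroidal 1,4-dien-3-ones.

Step 3
Reactants: 4 (R)-carvone; 3 4,4-dimethoxy-2-methylcyclohex-2-en-1-one
Product: 7 trimethylsilyl enol ether of the Michael adduct (C9–C10 bond in place; C1=C14–OSiMe3; C9 trans to isopropenyl), via lithium dienolate 5 (not isolated), via adduct lithium enolate 6 (not isolated)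
Conditions: LiN(iPr)2, THF, −78 °C; 3, −78 → −30 °C; Me3SiCl, Et3N, −78 °C
Reagents that add atoms: chlorotrimethylsilane, C[Si](C)(C)Cl
Why: Michael addition of the kinetic cross-conjugated dienolate 5 to the β-carbon of 3 (made electrophilic by the two alkoxy groups next to it), warming to let any 1,2-adduct revert, followed by O-silylation of enolate 6 before it can attack the carvone enone; the C9–C10 bond forms anti to the isopropenyl group on the neighbouring carbon, which sets C9.

Step 4
Reactants: 7 trimethylsilyl enol ether of the Michael adduct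
Product: 8 bis-enone (carvone bearing at C9 the 6,6-dimethoxy-2-methyl-3-oxocyclohex-1-enyl ring A unit trans to isopropenyl)
Conditions: Pd(OAc)2 (1.05 equiv), MeCN, rt
Reagents that add atoms: none
Why: Saegusa–Ito dehydrogenation, in which divalent palladium adds to C1 of the silyl enol ether and β-hydride loss from C10 restores the tetrasubstituted C1=C10 enone, while C9 (α to one ketone and vinylogous to the other) remains free to settle trans to the isopropenyl group.

Step 5
Reactants: 8 bis-enone
Product: 9 (14S)-allylic alcohol of 8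
Conditions: (R)-2-methyl-CBS-oxazaborolidine (20 mol %), catecholborane, toluene, −78 °C
Reagents that add atoms: none
Why: Corey–Bakshi–Shibata reduction: the ring A ketone with a CH2 flank binds the catalyst far more readily than the carvone ketone next to the fully substituted C9, and with the methyl-bearing alkene carbon as the large group the (R)-catalyst should give the (14S)-alcohol, so C14 is set by the reagent.

Step 6
Reactants: 9 (14S)-allylic alcohol
Product: 10 C14 tert-butyldimethylsilyl ether of 9
Conditions: t-BuMe2SiCl, imidazole, DMF, rt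
Reagents that add atoms: tert-butyldimethylsilyl chloride, CC(C)(C)[Si](C)(C)Cl
Why: Standard silylation of a secondary alcohol (silyl ether formation), giving a group that survives organometallics, KH and Lewis acid.

Step 7
Reactants: 11 ethynyldimethylphenylsilane
Product: 12 (E)-1-(dimethylphenylsilyl)-2-(tributylstannyl)ethene
Conditions: Bu3SnH, AIBN (cat.), neat, 90 °C
Reagents that add atoms: tributyltin hydride, CCCC[SnH](CCCC)CCCC
Why: Radical hydrostannation of a terminal alkyne, in which reversible stannyl radical addition leads to the more stable (E)-1-silyl-2-stannylethene.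

Step 8
Reactants: 12 (E)-1-(dimethylphenylsilyl)-2-(tributylstannyl)ethene; 10 C14 silyl ether
Product: 14 oxy-Cope precursor (tertiary C4 alcohol with the (E)-2-(dimethylphenylsilyl)vinyl group on C4 trans to the ring A cyclohexenyl group on C9), via silylvinyllithium 13 (not isolated)
Conditions: 12, n-BuLi, THF, −78 °C; CeCl3, −78 °C; 10, −78 → −40 °C; aq NH4Cl
Reagents that add atoms: none
Why: Tin–lithium exchange and 1,2-addition of the derived organocerium reagent, whose low basicity spares the acidic C9–H; attack on the C4 carbonyl anti to the large C9 substituent puts the silylvinyl group trans to it.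

Step 9
Reactants: 14 oxy-Cope precursor
Product: 17 (1R,2S)-cyclodecadienone fused to ring A (C4 ketone; (5Z)-enone; (9Z)-alkene; C2 SiMe2Ph; C11 dimethyl ketal; C14 silyl ether), via potassium alkoxide 15 (not isolated), via potassium enolate 16 (not isolated)
Conditions: KH, 18-crown-6, THF, 0 °C → rt; aq NH4Cl, −78 °C
Reagents that add atoms: none
Why: The potassium alkoxide 15, freed of its counter-ion by the crown ether, weakens the C4–C9 bond and undergoes a [3,3]-sigmatropic shift across C2=C3–C4–C9–C10=C1 to enolate 16, which is protonated at C3 on quenching; the closest known reaction is the anionic oxy-Cope ring expansion of trans-1,2-dialkenylcyclohexanols to cyclodec-5-enones, here with a fully substituted C10=C1 terminus. The ten-membered ring is closed by four-atom ring expansion of the carvone ring (C1–C2 formed, C4–C9 broken) through a chair transition state, not by end-to-end cyclisation. C1 is set by the geometry of the ring A alkene (C15, cis to C9, is axial and C14 equatorial in the chair) and C2 by the (E)-geometry of the vinylsilane (silicon equatorial), each alkene reacting on the single face that the chair exposes. The sense of the chair is dictated by C8 and C9: with C9 trans to the isopropenyl group, C8 and both alkenyl groups are equatorial on the carvone half-chair, which gives the (Z)-C9=C10 alkene and leaves C5=C6 (Z). The step needs this 1,5-diene to react in preference to the one that runs through the ring alkene C5=C6, which could engage only through a boat with the ring A substituent axial, and it needs the enolate not to eliminate, which is secured by having silicon and not oxygen at C2. Quenching cold keeps the new 1,5-diene (C5=C6 and C9=C10) from rearranging further.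

Step 10
Reactants: 17 cyclodecadienone
Product: 18 9,10-epoxide of 17 (oxygen syn to C15)
Conditions: mCPBA, NaHCO3, CH2Cl2, −20 °C
Reagents that add atoms: 3-chloroperbenzoic acid, OOC(=O)c1cccc(Cl)c1
Why: Prilezhaev epoxidation, chemoselective for the strained electron-rich (Z)-trisubstituted alkene over the enone and the isopropenyl group, on the only open face of the (Z)-alkene, the one syn to C15 (the C2–C8 chain covers the other).

Step 11
Reactants: 18 9,10-epoxide
Product: 19 4,9-diketone with H-10 anti to C15 (trans ring fusion)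
Conditions: BF3·OEt2 (1 equiv), CH2Cl2, −78 °C
Reagents that add atoms: none
Why: Meinwald rearrangement: ionisation at the tertiary C10 is met by a 1,2-hydride shift from C9 to the face opposite the leaving oxygen (the stereospecific course known from steroidal 5,6-epoxides), so that H-10 arrives anti to C15 and the ring fusion is trans; C5=C6 is deactivated as an enone, and migration of C8 would create two adjacent quaternary carbons.

Step 12
Reactants: 19 4,9-diketone
Product: 20 (4R)-allylic alcohol 9-ketone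
Conditions: (S)-2-methyl-CBS-oxazaborolidine (30 mol %), catecholborane, toluene/CH2Cl2, −78 °C
Reagents that add atoms: none
Why: Corey–Bakshi–Shibata reduction of the C4 enone, with the methyl-bearing alkene carbon C5 as the large group and C3H2 as the small one, so that the (S)-catalyst should give the (4R)-alcohol, while the C9 ketone between two tertiary carbons is too hindered to bind the catalyst.

Step 13
Reactants: 20 (4R)-allylic alcohol 9-ketone
Product: 21 4,9-diol (C9 configured as in the target)
Conditions: NaBH4, CeCl3·7H2O, MeOH, −40 → 0 °C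
Reagents that add atoms: none
Why: Hydride reduction under Luche conditions (non-basic, so C8 and C10 do not epimerise) following Felkin–Anh control from C10: hydride enters from the outer face of the ring carbonyl, anti to the quaternary C1, which gives the C9 configuration of the target.

Step 14
Reactants: 21 4,9-diol
Product: 22 2,4,9,14-tetraol
Conditions: KH, t-BuOOH, N-methylpyrrolidone, rt; Bu4NF, 70 °C
Reagents that add atoms: tert-butyl hydroperoxide, CC(C)(C)OO
Why: Fleming–Tamao oxidation under basic peroxide conditions, which spare the three alkenes: the phenyl group is lost from silicon, C2 migrates from silicon to oxygen with retention, and fluoride removes the C14 silyl ether in the same flask.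

Step 15
Reactants: 22 2,4,9,14-tetraol
Product: 23 2,4,9,14-tetrakis(tert-butyldimethylsilyl) ether
Conditions: t-BuMe2SiOTf, 2,6-lutidine, CH2Cl2, 0 °C → rt
Reagents that add atoms: tert-butyldimethylsilyl trifluoromethanesulfonate, CC(C)(C)[Si](C)(C)OS(=O)(=O)C(F)(F)F
Why: Silyl ether formation with the triflate, reactive enough for the hindered C2, C9 and C14 hydroxyls; silyl groups are chosen because an acyloxy group at C9 would be eliminated from the C8 enolate of step 19.

Step 16
Reactants: 23 tetrakis-silyl ether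
Product: 24 C19 primary alcohol (both C17 epimers)
Conditions: 9-BBN, THF, 50 °C; H2O2, aq NaOH, 0 °C
Reagents that add atoms: hydrogen peroxide, OO
Why: Hydroboration–oxidation: 9-BBN adds only to the 1,1-disubstituted alkene with boron on the terminal C19, the trisubstituted C5=C6 being left, and C17 is formed without reliable control, to be corrected in step 21.

Step 17
Reactants: 24 C19 primary alcohol
Product: 25 C19 carboxylic acid
Conditions: TEMPO (20 mol %), PhI(OAc)2, MeCN/pH 7 buffer, rt
Reagents that add atoms: water, O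
Why: Oxoammonium (TEMPO) oxidation of the primary alcohol through the aldehyde hydrate to the carboxylic acid, without touching the alkene, silyl ethers or ketal.

Step 18
Reactants: 25 C19 carboxylic acid
Product: 26 5-en-7-one carboxylic acid
Conditions: Rh2(cap)4 (1 mol %), t-BuOOH, K2CO3, CH2Cl2, rt
Reagents that add atoms: tert-butyl hydroperoxide, CC(C)(C)OO
Why: Allylic C–H oxidation by tert-butylperoxyl radicals under catalysis by dirhodium tetracaprolactamate, directed to the CH2 on the CH end of the trisubstituted alkene (the course of C7 oxidation in Δ5-steroids), C4–H being tertiary, silyloxy-shielded and held in the alkene plane.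

Step 19
Reactants: 26 5-en-7-one carboxylic acid
Product: 28 8-hydroxy-5-en-7-one carboxylic acid, via dipotassium carboxylate enolate 27 (not isolated)
Conditions: KN(SiMe3)2 (2.2 equiv), THF, −78 °C; 2-(phenylsulfonyl)-3-phenyloxaziridine, −78 °C; aq NH4Cl
Reagents that add atoms: 2-(phenylsulfonyl)-3-phenyloxaziridine, O=S(=O)(c1ccccc1)N1OC1c1ccccc1
Why: Davis hydroxylation of the cross-conjugated potassium enolate (C8 carries the only α'-hydrogen and the carboxylate is inert): with H-9 eclipsing the enolate to relieve allylic strain and the ring bond C9–C10 perpendicular, oxygen enters anti to C10, which gives the C8 configuration of the target.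

Step 20
Reactants: 28 8-hydroxy-5-en-7-one carboxylic acid
Product: 30 7,19-γ-lactone with free 8-OH (both C17 epimers), via dihydroxy acid 29 (not isolated)
Conditions: Zn(BH4)2, Et2O, −30 °C; aq NH4Cl; then EDC·HCl, DMAP, CH2Cl2, rt
Reagents that add atoms: none
Why: Chelation-controlled 1,2-reduction, zinc bridging the ketone and the 8-OH and hydride entering from the outer face anti to the ring bond C8–C9, gives the 7-OH cis to the 8-OH; carbodiimide (Steglich) lactonisation then closes the five-membered lactone onto the secondary 7-OH.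

Step 21
Reactants: 30 γ-lactone (C17 epimers)
Product: 31 (17R)-γ-lactone
Conditions: DBU, toluene, 80 °C
Reagents that add atoms: none
Why: Base-mediated epimerisation α to the lactone carbonyl (enolisation–reprotonation) should converge both C17 epimers on the more stable one, with C18 anti to the C9 branch on C8 and syn to the small hydroxyl, as in the target.

Step 22
Reactants: 31 (17R)-γ-lactone
Product: 32 5,6-epoxide of 31 (oxygen anti to C8 and to the C4 silyl ether)
Conditions: dimethyldioxirane, acetone, 0 °C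
Reagents that add atoms: dimethyldioxirane, CC1(C)OO1
Why: Epoxidation with dimethyldioxirane, which responds to sterics and not to hydroxyl direction: allylic strain holds H-4 and H-7 in the alkene plane and so places the C4 silyl ether and the quaternary C8 on one face, leaving the other to the oxidant.

Step 23
Reactants: 32 5,6-epoxide
Product: 33 6-hydroxy-5(16)-ene
Conditions: Cp2TiCl2 (2.5 equiv), Mn, THF, rt; dilute HCl work-up
Reagents that add atoms: none
Why: Epoxide to allylic alcohol isomerisation by trivalent titanium (Cp2TiCl, Nugent–RajanBabu opening): homolysis at the tertiary C5 and hydrogen-atom loss from the C16 methyl to a second Cp2TiCl give the exocyclic alkene, the C6–O bond and its configuration being untouched.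

Step 24
Reactants: 33 6-hydroxy-5(16)-ene
Product: 34 C11 ketone
Conditions: PPTS, acetone/H2O, 40 °C
Reagents that add atoms: water, O
Why: Acid-catalysed ketal hydrolysis under conditions mild enough for the silyl ethers, the lactone and the allylic alcohol, and too mild to enolise the ketone towards the tertiary C10.

Step 25
Reactants: 34 C11 ketone
Product: 35 5(16),11(20)-diene 6-alcohol
Conditions: Zn, CH2Br2, TiCl4, THF/CH2Cl2, 0 °C → rt
Reagents that add atoms: dibromomethane, BrCBr
Why: Takai–Lombardo methylenation, a non-basic carbonyl olefination that neither epimerises C10 nor eliminates the β-silyloxy group at C9 and that tolerates the lactone and the free hydroxyls.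

Step 26
Reactants: 35 5(16),11(20)-diene 6-alcohol
Product: 36 6-chloride (C6 as in the target)
Conditions: PPh3, hexachloroacetone, CH2Cl2, 0 °C
Reagents that add atoms: hexachloroacetone, ClC(Cl)(Cl)C(=O)C(Cl)(Cl)Cl
Why: Appel-type chlorination with PPh3 and hexachloroacetone: the alkoxyphosphonium salt of the secondary allylic alcohol is displaced by chloride with inversion and without allylic transposition, which turns the 6-OH into the 6-chloride of the target, the tertiary 8-OH being inert.

Step 27
Reactants: 36 6-chloride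
Product: 37 2,4,9,14-tetraol chloride
Conditions: HF·pyridine, THF, 0 °C → rt
Reagents that add atoms: none
Why: Fluoride-mediated cleavage of the four silyl ethers, which the lactone, the allylic chloride and both exocyclic alkenes should survive.

Step 28
Reactants: 37 2,4,9,14-tetraol chloride
Product: 38 CNP0186618.1 (target)
Conditions: Ac2O, pyridine, DMAP (cat.), CH2Cl2, 0 °C → rt
Reagents that add atoms: acetic anhydride, CC(=O)OC(C)=O
Why: Acetylation (nucleophilic catalysis by DMAP) of the four secondary hydroxyls, the tertiary 8-OH being too hindered to react under these conditions.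

Compound list
1 | 4-methoxy-2-methylphenol | COc1ccc(O)c(C)c1 | starting material
2 | 4,4-dimethoxy-2-methylcyclohexa-2,5-dien-1-one | COC1(OC)C=CC(=O)C(C)=C1 | intermediate
3 | 4,4-dimethoxy-2-methylcyclohex-2-en-1-one | COC1(OC)CCC(=O)C(C)=C1 | intermediate
4 | (R)-carvone | CC1=CC[C@H](CC1=O)C(C)=C | starting material
5 | lithium dienolate of (R)-carvone (deprotonated at the later C9) | [Li]OC1=C[C@H](C(C)=C)CC=C1C | intermediate
6 | lithium enolate (C1=C14–OLi) of the Michael adduct, C10 unassigned | [C@H]1(C(C)=C)[C@H](C2C(C)=C(O[Li])CCC2(OC)OC)C(=O)C(C)=CC1 | intermediate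
7 | trimethylsilyl enol ether of the Michael adduct, C10 unassigned | [C@H]1(C(C)=C)[C@H](C2C(C)=C(O[Si](C)(C)C)CCC2(OC)OC)C(=O)C(C)=CC1 | intermediate
8 | bis-enone, ring A unit on C9 trans to isopropenyl | [C@H]1(C(C)=C)[C@H](C2=C(C)C(=O)CCC2(OC)OC)C(=O)C(C)=CC1 | intermediate
9 | (14S)-allylic alcohol | [C@H]1(C(C)=C)[C@H](C2=C(C)[C@@H](O)CCC2(OC)OC)C(=O)C(C)=CC1 | intermediate
10 | C14 tert-butyldimethylsilyl ether | [C@H]1(C(C)=C)[C@H](C2=C(C)[C@@H](O[Si](C)(C)C(C)(C)C)CCC2(OC)OC)C(=O)C(C)=CC1 | intermediate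
11 | ethynyldimethylphenylsilane | C#C[Si](C)(C)c1ccccc1 | starting material
12 | (E)-1-(dimethylphenylsilyl)-2-(tributylstannyl)ethene | CCCC[Sn](CCCC)(CCCC)/C=C/[Si](C)(C)c1ccccc1 | intermediate
13 | (E)-2-(dimethylphenylsilyl)vinyllithium | [Li]/C=C/[Si](C)(C)c1ccccc1 | intermediate
14 | oxy-Cope precursor, 1-(silylvinyl)-6-(cyclohexenyl)cyclohexenol | [C@H]1(C(C)=C)[C@H](C2=C(C)[C@@H](O[Si](C)(C)C(C)(C)C)CCC2(OC)OC)[C@@](O)(/C=C/[Si](C)(C)c2ccccc2)C(C)=CC1 | intermediate
15 | potassium alkoxide of 14 | [C@H]1(C(C)=C)[C@H](C2=C(C)[C@@H](O[Si](C)(C)C(C)(C)C)CCC2(OC)OC)[C@@](O[K])(/C=C/[Si](C)(C)c2ccccc2)C(C)=CC1 | intermediate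
16 | potassium enolate (C3=C4–OK) of 17 | [C@H]1(C(C)=C)/C=C2\C(OC)(OC)CC[C@H](O[Si](C)(C)C(C)(C)C)[C@]2(C)[C@@H]([Si](C)(C)c2ccccc2)/C=C(O[K])/C(C)=C\C1 | intermediate
17 | (1R,2S)-cyclodecadienone fused to ring A, C2 silane | [C@H]1(C(C)=C)/C=C2\C(OC)(OC)CC[C@H](O[Si](C)(C)C(C)(C)C)[C@]2(C)[C@@H]([Si](C)(C)c2ccccc2)CC(=O)/C(C)=C\C1 | intermediate
18 | 9,10-epoxide, oxygen syn to C15 | [C@H]1(C(C)=C)[C@@H]2O[C@]23C(OC)(OC)CC[C@H](O[Si](C)(C)C(C)(C)C)[C@]3(C)[C@@H]([Si](C)(C)c3ccccc3)CC(=O)/C(C)=C\C1 | intermediate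
19 | 4,9-diketone, trans ring fusion | [C@H]1(C(C)=C)C(=O)[C@H]2C(OC)(OC)CC[C@H](O[Si](C)(C)C(C)(C)C)[C@]2(C)[C@@H]([Si](C)(C)c2ccccc2)CC(=O)/C(C)=C\C1 | intermediate
20 | (4R)-allylic alcohol 9-ketone | [C@H]1(C(C)=C)C(=O)[C@H]2C(OC)(OC)CC[C@H](O[Si](C)(C)C(C)(C)C)[C@]2(C)[C@@H]([Si](C)(C)c2ccccc2)C[C@@H](O)/C(C)=C\C1 | intermediate
21 | 4,9-diol | [C@H]1(C(C)=C)[C@@H](O)[C@H]2C(OC)(OC)CC[C@H](O[Si](C)(C)C(C)(C)C)[C@]2(C)[C@@H]([Si](C)(C)c2ccccc2)C[C@@H](O)/C(C)=C\C1 | intermediate
22 | 2,4,9,14-tetraol | [C@H]1(C(C)=C)[C@@H](O)[C@H]2C(OC)(OC)CC[C@H](O)[C@]2(C)[C@@H](O)C[C@@H](O)/C(C)=C\C1 | intermediate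
23 | 2,4,9,14-tetrakis(tert-butyldimethylsilyl) ether | [C@H]1(C(C)=C)[C@@H](O[Si](C)(C)C(C)(C)C)[C@H]2C(OC)(OC)CC[C@H](O[Si](C)(C)C(C)(C)C)[C@]2(C)[C@@H](O[Si](C)(C)C(C)(C)C)C[C@@H](O[Si](C)(C)C(C)(C)C)/C(C)=C\C1 | intermediate
24 | C19 primary alcohol, C17 epimers | [C@H]1(C(C)CO)[C@@H](O[Si](C)(C)C(C)(C)C)[C@H]2C(OC)(OC)CC[C@H](O[Si](C)(C)C(C)(C)C)[C@]2(C)[C@@H](O[Si](C)(C)C(C)(C)C)C[C@@H](O[Si](C)(C)C(C)(C)C)/C(C)=C\C1 | intermediate
25 | C19 carboxylic acid, C17 epimers | [C@H]1(C(C)C(O)=O)[C@@H](O[Si](C)(C)C(C)(C)C)[C@H]2C(OC)(OC)CC[C@H](O[Si](C)(C)C(C)(C)C)[C@]2(C)[C@@H](O[Si](C)(C)C(C)(C)C)C[C@@H](O[Si](C)(C)C(C)(C)C)/C(C)=C\C1 | intermediate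
26 | 5-en-7-one carboxylic acid, C17 epimers | [C@H]1(C(C)C(O)=O)[C@@H](O[Si](C)(C)C(C)(C)C)[C@H]2C(OC)(OC)CC[C@H](O[Si](C)(C)C(C)(C)C)[C@]2(C)[C@@H](O[Si](C)(C)C(C)(C)C)C[C@@H](O[Si](C)(C)C(C)(C)C)/C(C)=C\C1=O | intermediate
27 | dipotassium carboxylate C7=C8 enolate of 26 | C=1(C(C)C(=O)O[K])[C@@H](O[Si](C)(C)C(C)(C)C)[C@H]2C(OC)(OC)CC[C@H](O[Si](C)(C)C(C)(C)C)[C@]2(C)[C@@H](O[Si](C)(C)C(C)(C)C)C[C@@H](O[Si](C)(C)C(C)(C)C)/C(C)=C\C=1O[K] | intermediate
28 | 8-hydroxy-5-en-7-one carboxylic acid, C17 epimers | [C@@]1(O)(C(C)C(O)=O)[C@@H](O[Si](C)(C)C(C)(C)C)[C@H]2C(OC)(OC)CC[C@H](O[Si](C)(C)C(C)(C)C)[C@]2(C)[C@@H](O[Si](C)(C)C(C)(C)C)C[C@@H](O[Si](C)(C)C(C)(C)C)/C(C)=C\C1=O | intermediate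
29 | 7,8-dihydroxy acid, C17 epimers | [C@@]1(O)(C(C)C(O)=O)[C@@H](O[Si](C)(C)C(C)(C)C)[C@H]2C(OC)(OC)CC[C@H](O[Si](C)(C)C(C)(C)C)[C@]2(C)[C@@H](O[Si](C)(C)C(C)(C)C)C[C@@H](O[Si](C)(C)C(C)(C)C)/C(C)=C\[C@@H]1O | intermediate
30 | 7,19-γ-lactone with free 8-OH, C17 epimers | COC1(OC)CC[C@H](O[Si](C)(C)C(C)(C)C)[C@]2(C)[C@@H](O[Si](C)(C)C(C)(C)C)C[C@@H](O[Si](C)(C)C(C)(C)C)/C(C)=C\[C@@H]3OC(=O)C(C)[C@@]3(O)[C@@H](O[Si](C)(C)C(C)(C)C)[C@@H]12 | intermediate
31 | (17R)-γ-lactone | COC1(OC)CC[C@H](O[Si](C)(C)C(C)(C)C)[C@]2(C)[C@@H](O[Si](C)(C)C(C)(C)C)C[C@@H](O[Si](C)(C)C(C)(C)C)/C(C)=C\[C@@H]3OC(=O)[C@H](C)[C@@]3(O)[C@@H](O[Si](C)(C)C(C)(C)C)[C@@H]12 | intermediate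
32 | 5,6-epoxide | COC1(OC)CC[C@H](O[Si](C)(C)C(C)(C)C)[C@]2(C)[C@@H](O[Si](C)(C)C(C)(C)C)C[C@@H](O[Si](C)(C)C(C)(C)C)[C@@]4(C)O[C@H]4[C@@H]3OC(=O)[C@H](C)[C@@]3(O)[C@@H](O[Si](C)(C)C(C)(C)C)[C@@H]12 | intermediate
33 | 6-hydroxy-5(16)-ene | COC1(OC)CC[C@H](O[Si](C)(C)C(C)(C)C)[C@]2(C)[C@@H](O[Si](C)(C)C(C)(C)C)C[C@@H](O[Si](C)(C)C(C)(C)C)C(=C)[C@@H](O)[C@@H]3OC(=O)[C@H](C)[C@@]3(O)[C@@H](O[Si](C)(C)C(C)(C)C)[C@@H]12 | intermediate
34 | C11 ketone | O=C1CC[C@H](O[Si](C)(C)C(C)(C)C)[C@]2(C)[C@@H](O[Si](C)(C)C(C)(C)C)C[C@@H](O[Si](C)(C)C(C)(C)C)C(=C)[C@@H](O)[C@@H]3OC(=O)[C@H](C)[C@@]3(O)[C@@H](O[Si](C)(C)C(C)(C)C)[C@@H]12 | intermediate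
35 | 5(16),11(20)-diene 6-alcohol | C=C1CC[C@H](O[Si](C)(C)C(C)(C)C)[C@]2(C)[C@@H](O[Si](C)(C)C(C)(C)C)C[C@@H](O[Si](C)(C)C(C)(C)C)C(=C)[C@@H](O)[C@@H]3OC(=O)[C@H](C)[C@@]3(O)[C@@H](O[Si](C)(C)C(C)(C)C)[C@@H]12 | intermediate
36 | 6-chloride | C=C1CC[C@H](O[Si](C)(C)C(C)(C)C)[C@]2(C)[C@@H](O[Si](C)(C)C(C)(C)C)C[C@@H](O[Si](C)(C)C(C)(C)C)C(=C)[C@H](Cl)[C@@H]3OC(=O)[C@H](C)[C@@]3(O)[C@@H](O[Si](C)(C)C(C)(C)C)[C@@H]12 | intermediate
37 | 2,4,9,14-tetraol chloride | C=C1CC[C@H](O)[C@]2(C)[C@@H](O)C[C@@H](O)C(=C)[C@H](Cl)[C@@H]3OC(=O)[C@H](C)[C@@]3(O)[C@@H](O)[C@@H]12 | intermediate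
38 | CNP0186618.1, (1R,2S,4R,6S,7R,8R,9S,10S,14S,17R)-2,4,9,14-tetraacetoxy-6-chloro-8-hydroxybriara-5(16),11(20)-dien-19,7-olide | C=C1CC[C@H](OC(C)=O)[C@]2(C)[C@@H](OC(C)=O)C[C@@H](OC(C)=O)C(=C)[C@H](Cl)[C@@H]3OC(=O)[C@H](C)[C@@]3(O)[C@@H](OC(C)=O)[C@@H]12 | target

Total step count: 28 (step 7 is the side branch to the vinylstannane).
Longest linear sequence: 27 steps (steps 1–6 and 8–28, from 4-methoxy-2-methylphenol); 25 steps from (R)-carvone.

The three steps most likely to fail

Step 9 (key step). The crowded chair, which must join a fully substituted C1 to C2, may close more slowly than the alkoxide fragments (heterolysis of C4–C9 without recombination at C1, or proton transfer from C9). The fallback runs the same shift without a charged oxygen and sets out from 14. The tertiary alcohol is silylated (Me3SiCl, imidazole, DMF) to the C4 trimethylsilyl ether F1. Thermolysis of F1 in degassed o-dichlorobenzene at about 200 °C (neutral siloxy-Cope rearrangement through the same chair) should give the C3=C4 trimethylsilyl enol ether F2. Cleavage of the enol ether with KF in methanol returns the route at 17.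

Step 11. The Lewis acid may ionise the neighbouring C11 ketal, or the ring carbon C8 may migrate in place of hydride and contract the ring. The fallback replaces the cationic shift by a radical opening and sets out from 18. Cp2TiCl2 (catalytic), Mn, 2,4,6-collidine hydrochloride and 1,4-cyclohexadiene in THF should open the epoxide at the tertiary C10; hydrogen-atom transfer to the C10 radical on the face anti to the axial C15 methyl gives the C9 alcohol F3. Oxidation of F3 with Dess–Martin periodinane returns the route at 19.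

Step 22. Facial selectivity in the oxidation of the C5=C6 alkene may be poor or reversed, which after steps 23 and 26 would put chlorine on the wrong face of C6. The fallback uses the same facial preference without the inversion and sets out from 31. Ene-type chlorination with Ca(OCl)2 and CO2 in CH2Cl2/H2O at 0 °C delivers chlorine to C6 on the face the electrophile prefers, with loss of a C16 hydrogen, to give the 6-chloro-5(16)-ene ketal F4. Hydrolysis of the ketal (PPTS, acetone/H2O) gives the C11 ketone F5, and methylenation of F5 (Zn, CH2Br2, TiCl4) returns the route at 36.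

Further compounds
F1 | step 9 | C4 trimethylsilyl ether of 14 | [C@H]1(C(C)=C)[C@H](C2=C(C)[C@@H](O[Si](C)(C)C(C)(C)C)CCC2(OC)OC)[C@@](O[Si](C)(C)C)(/C=C/[Si](C)(C)c2ccccc2)C(C)=CC1
F2 | step 9 | C3=C4 trimethylsilyl enol ether of 17 | [C@H]1(C(C)=C)/C=C2\C(OC)(OC)CC[C@H](O[Si](C)(C)C(C)(C)C)[C@]2(C)[C@@H]([Si](C)(C)c2ccccc2)/C=C(O[Si](C)(C)C)/C(C)=C\C1
F3 | step 11 | C9 alcohol from reductive opening of 18 (H-10 anti to C15) | [C@H]1(C(C)=C)[C@H](O)[C@H]2C(OC)(OC)CC[C@H](O[Si](C)(C)C(C)(C)C)[C@]2(C)[C@@H]([Si](C)(C)c2ccccc2)CC(=O)/C(C)=C\C1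
F4 | step 22 | 6-chloro-5(16)-ene C11 dimethyl ketal | COC1(OC)CC[C@H](O[Si](C)(C)C(C)(C)C)[C@]2(C)[C@@H](O[Si](C)(C)C(C)(C)C)C[C@@H](O[Si](C)(C)C(C)(C)C)C(=C)[C@H](Cl)[C@@H]3OC(=O)[C@H](C)[C@@]3(O)[C@@H](O[Si](C)(C)C(C)(C)C)[C@@H]12
F5 | step 22 | 6-chloro-5(16)-ene C11 ketone | O=C1CC[C@H](O[Si](C)(C)C(C)(C)C)[C@]2(C)[C@@H](O[Si](C)(C)C(C)(C)C)C[C@@H](O[Si](C)(C)C(C)(C)C)C(=C)[C@H](Cl)[C@@H]3OC(=O)[C@H](C)[C@@]3(O)[C@@H](O[Si](C)(C)C(C)(C)C)[C@@H]12
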